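## Retrosynthetic overview

1. Target 21 is epioritin-(4β→6)-melacacidin. Desilylation and hydrogenolysis lead back to the protected dimer 19, whose only bond between the flavan units is C4 (upper) to C6 (lower).
2. 19 comes from a thiophilic Friedel–Crafts union of the 4β-benzylsulfanyl upper unit 18 (electrophile, sets upper C4) with the 4-O-silyl lower unit 10 (nucleophile at C6).
3. 18 and 10 come from the all-cis 3-O-benzyl flavan-3,4-diols 17 and 9. Each is made by a new enantioselective all-cis hydrogenation of a 3-benzyloxyflavone (15, 7) that sets C2, C3 and C4 in one step.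
4. 7 and 15 come from flavonols 6 and 14 (Algar–Flynn–Oyamada, which closes the pyranone ring C of each unit), from chalcones 4 and 12, from the common ketone 2 and aldehydes 3 and 11.
5. Ring order: rings A and B are bought; ring C of the lower unit is closed (step 3) and reduced (step 5), then ring C of the upper unit (steps 8, 10); the units are joined last.

Assumption: the (R,R) carbene ligand is taken to deliver hydrogen to the face that gives the 2R series; if the sense of induction is the opposite, the (S,S) salt is used with nothing else changed.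

Note: where a descriptor at one carbon differs between compounds (C3 in 8, 10, 16, 18; upper C4 in 19), only CIP priorities change; no centre is inverted after it is set.

## Steps

Step 1
Reactants: 1 1-(2,3,4-trihydroxyphenyl)ethanone
Product: 2 1-[3,4-bis(benzyloxy)-2-hydroxyphenyl]ethanone
Conditions: BnBr (2.05 equiv), K2CO3 (2.2 equiv), DMF, 25 °C, 16 h
Reagents that add atoms: benzyl bromide, BrCc1ccccc1
Why: Williamson etherification in which the 2-OH, hydrogen-bonded to the ketone and least acidic, stays free while O3 and O4 are benzylated; no stereocentre.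

Step 2
Reactants: 2 1-[3,4-bis(benzyloxy)-2-hydroxyphenyl]ethanone; 3 3,4-bis(benzyloxy)benzaldehyde
Product: 4 (E)-1-[3,4-bis(benzyloxy)-2-hydroxyphenyl]-3-[3,4-bis(benzyloxy)phenyl]prop-2-en-1-one
Conditions: KOH (50% aq), EtOH/THF, 25 °C, 36 h
Reagents that add atoms: none
Why: Claisen–Schmidt aldol condensation; dehydration to the conjugated enone gives only the E alkene.

Step 3
Reactants: 4 (E)-1-[3,4-bis(benzyloxy)-2-hydroxyphenyl]-3-[3,4-bis(benzyloxy)phenyl]prop-2-en-1-one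
Product: 6 7,8-bis(benzyloxy)-2-[3,4-bis(benzyloxy)phenyl]-3-hydroxy-4H-chromen-4-one, via racemic trans-dihydroflavonol 5 (not isolated)
Conditions: H2O2 (30% aq, 5 equiv), NaOH (2 M aq), MeOH/THF, 0 °C to 25 °C
Reagents that add atoms: hydrogen peroxide, OO
Why: Algar–Flynn–Oyamada oxidative cyclisation, which gives the flavonol and not an aurone because the chalcone has no 6'-substituent; the stereocentres of 5 are erased on oxidation.

Step 4
Reactants: 6 7,8-bis(benzyloxy)-2-[3,4-bis(benzyloxy)phenyl]-3-hydroxy-4H-chromen-4-one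
Product: 7 3,7,8-tris(benzyloxy)-2-[3,4-bis(benzyloxy)phenyl]-4H-chromen-4-one
Conditions: BnBr (1.3 equiv), K2CO3 (1.5 equiv), DMF, 50 °C
Reagents that add atoms: benzyl bromide, BrCc1ccccc1
Why: Williamson O-alkylation of the acidic flavonol 3-OH, which also removes the chelating 3-hydroxy-4-keto site before the hydrogenation.

Step 5
Reactants: 7 3,7,8-tris(benzyloxy)-2-[3,4-bis(benzyloxy)phenyl]-4H-chromen-4-one
Product: 9 (2R,3R,4R)-3,7,8-tris(benzyloxy)-2-[3,4-bis(benzyloxy)phenyl]chroman-4-ol, via cis-flavanone 8 (not isolated)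
Conditions: catalyst pre-formed from Ru(cod)(2-methylallyl)2 (5 mol %), (R,R)-SINpEt·HBF4 [1,3-bis((R)-1-(1-naphthyl)ethyl)-4,5-dihydroimidazolium tetrafluoroborate, 10 mol %] and KOtBu (10 mol %) in n-hexane at 70 °C; then 7, H2 (120 bar), toluene, 40 °C, 48 h
Reagents that add atoms: none
Why: Proposed new method: enantioselective all-cis hydrogenation of a 3-alkoxyflavone, a substrate class not yet shown for this catalyst; the closest known reaction is the hydrogenation of 3-unsubstituted flavones and chromones to cis-flavan-4-ols with the same chiral Ru–bis(N-heterocyclic carbene) system; the Ru hydride binds the pyranone C2=C3 bond and adds H2 syn to one enantioface (the naphthylethyl arms tell the faces apart by the 2-aryl group), which sets C2 and C3 cis in 8; the ketone of 8 is then reduced from the face anti to the cis 2-aryl and pseudo-axial 3-benzyloxy groups, so O4 ends cis to both; base is kept at or below the azolium loading so that 8 is not epimerised at C3.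

Step 6
Reactants: 9 (2R,3R,4R)-3,7,8-tris(benzyloxy)-2-[3,4-bis(benzyloxy)phenyl]chroman-4-ol
Product: 10 (2R,3S,4R)-3,7,8-tris(benzyloxy)-2-[3,4-bis(benzyloxy)phenyl]-4-(tert-butyldimethylsilyloxy)chromane (all-cis)
Conditions: TBSCl (1.5 equiv), imidazole (3 equiv), DMAP (cat.), DMF, 40 °C
Reagents that add atoms: tert-butyldimethylsilyl chloride, CC(C)(C)[Si](C)(C)Cl
Why: Silylation of the only free hydroxyl at oxygen, so no stereocentre is touched; the silyl ether blocks O-alkylation at O4 in step 12 and later shields the benzylic C4–O bond from hydrogenolysis.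

Step 7
Reactants: 2 1-[3,4-bis(benzyloxy)-2-hydroxyphenyl]ethanone; 11 4-(benzyloxy)benzaldehyde
Product: 12 (E)-1-[3,4-bis(benzyloxy)-2-hydroxyphenyl]-3-[4-(benzyloxy)phenyl]prop-2-en-1-one
Conditions: KOH (50% aq), EtOH/THF, 25 °C, 36 h
Reagents that add atoms: none
Why: Claisen–Schmidt aldol condensation giving the E enone, as in step 2.

Step 8
Reactants: 12 (E)-1-[3,4-bis(benzyloxy)-2-hydroxyphenyl]-3-[4-(benzyloxy)phenyl]prop-2-en-1-one
Product: 14 7,8-bis(benzyloxy)-2-[4-(benzyloxy)phenyl]-3-hydroxy-4H-chromen-4-one, via racemic trans-dihydroflavonol 13 (not isolated)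
Conditions: H2O2 (30% aq, 5 equiv), NaOH (2 M aq), MeOH/THF, 0 °C to 25 °C
Reagents that add atoms: hydrogen peroxide, OO
Why: Algar–Flynn–Oyamada oxidative cyclisation to the flavonol, as in step 3.

Step 9
Reactants: 14 7,8-bis(benzyloxy)-2-[4-(benzyloxy)phenyl]-3-hydroxy-4H-chromen-4-one
Product: 15 3,7,8-tris(benzyloxy)-2-[4-(benzyloxy)phenyl]-4H-chromen-4-one
Conditions: BnBr (1.3 equiv), K2CO3 (1.5 equiv), DMF, 50 °C
Reagents that add atoms: benzyl bromide, BrCc1ccccc1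
Why: Williamson O-alkylation of the flavonol 3-OH, as in step 4.

Step 10
Reactants: 15 3,7,8-tris(benzyloxy)-2-[4-(benzyloxy)phenyl]-4H-chromen-4-one
Product: 17 (2R,3R,4R)-3,7,8-tris(benzyloxy)-2-[4-(benzyloxy)phenyl]chroman-4-ol, via cis-flavanone 16 (not isolated)
Conditions: catalyst pre-formed from Ru(cod)(2-methylallyl)2 (5 mol %), (R,R)-SINpEt·HBF4 (10 mol %) and KOtBu (10 mol %) in n-hexane at 70 °C; then 15, H2 (120 bar), toluene, 40 °C, 48 h
Reagents that add atoms: none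
Why: Proposed new method: the same enantioselective all-cis hydrogenation of a 3-alkoxyflavone as in step 5, closest to the known chiral Ru–bis(N-heterocyclic carbene) hydrogenation of 3-unsubstituted flavones to cis-flavan-4-ols; syn addition of H2 to one face of C2=C3 sets C2 and C3 cis in 16, and reduction of its ketone anti to the 2-aryl and 3-benzyloxy groups gives the all-cis alcohol.

Step 11
Reactants: 17 (2R,3R,4R)-3,7,8-tris(benzyloxy)-2-[4-(benzyloxy)phenyl]chroman-4-ol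
Product: 18 (2R,3S,4S)-3,7,8-tris(benzyloxy)-2-[4-(benzyloxy)phenyl]-4-(benzylsulfanyl)chromane (2,3-cis-3,4-trans)
Conditions: BnSH (5 equiv), BF3·OEt2 (0.2 equiv), CH2Cl2, −40 °C to 0 °C
Reagents that add atoms: phenylmethanethiol, SCc1ccccc1
Why: SN1 thiolysis of a flavan-4-ol, in which the Lewis acid ionises the benzylic 4-OH (cation stabilised by O1 and the 7-oxygen) and the thiol adds anti to the axial 3-benzyloxy group; C2 and C3 are untouched.

Step 12
Reactants: 18 (2R,3S,4S)-3,7,8-tris(benzyloxy)-2-[4-(benzyloxy)phenyl]-4-(benzylsulfanyl)chromane; 10 (2R,3S,4R)-3,7,8-tris(benzyloxy)-2-[3,4-bis(benzyloxy)phenyl]-4-(tert-butyldimethylsilyloxy)chromane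
Product: 19 (2R,3R,4R)-3,7,8-tris(benzyloxy)-2-[4-(benzyloxy)phenyl]-4-[(2R,3S,4R)-3,7,8-tris(benzyloxy)-2-[3,4-bis(benzyloxy)phenyl]-4-(tert-butyldimethylsilyloxy)chroman-6-yl]chromane
Conditions: AgBF4 (2.5 equiv), 2,6-di-tert-butyl-4-methylpyridine (3 equiv), 4 Å MS, THF, 0 °C, dark; 18 added slowly to 10 (3 equiv, excess recovered)
Reagents that add atoms: none
Why: Thiophilic Friedel–Crafts alkylation in which AgBF4 removes only the benzylsulfanyl group (the silyl ether of 10 is inert) and C6 of 10 (para to O1, ortho to the 7-benzyloxy group, while C5 is blocked by the peri silyloxy group) attacks the C4 cation anti to the axial 3-benzyloxy group, which sets the upper C4 centre 3,4-trans (4β); excess nucleophile suppresses oligomers.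

Step 13
Reactants: 19 (2R,3R,4R)-3,7,8-tris(benzyloxy)-2-[4-(benzyloxy)phenyl]-4-[(2R,3S,4R)-3,7,8-tris(benzyloxy)-2-[3,4-bis(benzyloxy)phenyl]-4-(tert-butyldimethylsilyloxy)chroman-6-yl]chromane
Product: 20 (2R,3R,4S)-4-[(2R,3S,4R)-4-(tert-butyldimethylsilyloxy)-2-(3,4-dihydroxyphenyl)-3,7,8-trihydroxychroman-6-yl]-2-(4-hydroxyphenyl)chromane-3,7,8-triol
Conditions: H2 (1 atm), Pd(OH)2/C, THF/EtOAc, 25 °C
Reagents that add atoms: none
Why: Hydrogenolysis of the nine benzyl ethers under neutral, methanol-free conditions; the bulky silyl ether keeps the benzylic lower C4–O bond from hydrogenolysis, and no stereocentre is touched.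

Step 14
Reactants: 20 (2R,3R,4S)-4-[(2R,3S,4R)-4-(tert-butyldimethylsilyloxy)-2-(3,4-dihydroxyphenyl)-3,7,8-trihydroxychroman-6-yl]-2-(4-hydroxyphenyl)chromane-3,7,8-triol
Product: 21 (2R,3R,4S)-4-[(2R,3R,4R)-2-(3,4-dihydroxyphenyl)-3,4,7,8-tetrahydroxychroman-6-yl]-2-(4-hydroxyphenyl)chromane-3,7,8-triol
Conditions: HF·pyridine, pyridine, THF, 0 °C to 25 °C; Sephadex LH-20
Reagents that add atoms: none
Why: Fluoride cleaves the Si–O bond at silicon, so the lower C4 configuration is kept, and the pyridine buffer prevents acid ionisation of the benzylic 4-OH.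

## Compound list

1 | 1-(2,3,4-trihydroxyphenyl)ethanone | CC(=O)c1ccc(O)c(O)c1O | starting material
2 | 1-[3,4-bis(benzyloxy)-2-hydroxyphenyl]ethanone | CC(=O)c1ccc(OCc2ccccc2)c(OCc2ccccc2)c1O | intermediate
3 | 3,4-bis(benzyloxy)benzaldehyde | O=Cc1ccc(OCc2ccccc2)c(OCc2ccccc2)c1 | starting material
4 | (E)-1-[3,4-bis(benzyloxy)-2-hydroxyphenyl]-3-[3,4-bis(benzyloxy)phenyl]prop-2-en-1-one | O=C(/C=C/c1ccc(OCc2ccccc2)c(OCc2ccccc2)c1)c1ccc(OCc2ccccc2)c(OCc2ccccc2)c1O | intermediate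
5 | racemic trans-7,8-bis(benzyloxy)-2-[3,4-bis(benzyloxy)phenyl]-3-hydroxychroman-4-one (both enantiomers written) | c1cc2c(c(OCc3ccccc3)c1OCc1ccccc1)O[C@H](c1ccc(OCc3ccccc3)c(OCc3ccccc3)c1)[C@@H](O)C2=O.c1cc2c(c(OCc3ccccc3)c1OCc1ccccc1)O[C@@H](c1ccc(OCc3ccccc3)c(OCc3ccccc3)c1)[C@H](O)C2=O | intermediate (not isolated)
6 | 7,8-bis(benzyloxy)-2-[3,4-bis(benzyloxy)phenyl]-3-hydroxy-4H-chromen-4-one | O=c1c(O)c(-c2ccc(OCc3ccccc3)c(OCc3ccccc3)c2)oc2c(OCc3ccccc3)c(OCc3ccccc3)ccc12 | intermediate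
7 | 3,7,8-tris(benzyloxy)-2-[3,4-bis(benzyloxy)phenyl]-4H-chromen-4-one | O=c1c(OCc2ccccc2)c(-c2ccc(OCc3ccccc3)c(OCc3ccccc3)c2)oc2c(OCc3ccccc3)c(OCc3ccccc3)ccc12 | intermediate
8 | (2R,3S)-3,7,8-tris(benzyloxy)-2-[3,4-bis(benzyloxy)phenyl]chroman-4-one (2,3-cis) | c1cc2c(c(OCc3ccccc3)c1OCc1ccccc1)O[C@H](c1ccc(OCc3ccccc3)c(OCc3ccccc3)c1)[C@H](OCc1ccccc1)C2=O | intermediate (not isolated)
9 | (2R,3R,4R)-3,7,8-tris(benzyloxy)-2-[3,4-bis(benzyloxy)phenyl]chroman-4-ol (2,3-cis-3,4-cis) | c1cc2c(c(OCc3ccccc3)c1OCc1ccccc1)O[C@H](c1ccc(OCc3ccccc3)c(OCc3ccccc3)c1)[C@H](OCc1ccccc1)[C@@H]2O | intermediate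
10 | (2R,3S,4R)-3,7,8-tris(benzyloxy)-2-[3,4-bis(benzyloxy)phenyl]-4-(tert-butyldimethylsilyloxy)chromane (all-cis) | c1cc2c(c(OCc3ccccc3)c1OCc1ccccc1)O[C@H](c1ccc(OCc3ccccc3)c(OCc3ccccc3)c1)[C@H](OCc1ccccc1)[C@@H]2O[Si](C)(C)C(C)(C)C | intermediate
11 | 4-(benzyloxy)benzaldehyde | O=Cc1ccc(OCc2ccccc2)cc1 | starting material
12 | (E)-1-[3,4-bis(benzyloxy)-2-hydroxyphenyl]-3-[4-(benzyloxy)phenyl]prop-2-en-1-one | O=C(/C=C/c1ccc(OCc2ccccc2)cc1)c1ccc(OCc2ccccc2)c(OCc2ccccc2)c1O | intermediate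
13 | racemic trans-7,8-bis(benzyloxy)-2-[4-(benzyloxy)phenyl]-3-hydroxychroman-4-one (both enantiomers written) | c1cc2c(c(OCc3ccccc3)c1OCc1ccccc1)O[C@H](c1ccc(OCc3ccccc3)cc1)[C@@H](O)C2=O.c1cc2c(c(OCc3ccccc3)c1OCc1ccccc1)O[C@@H](c1ccc(OCc3ccccc3)cc1)[C@H](O)C2=O | intermediate (not isolated)
14 | 7,8-bis(benzyloxy)-2-[4-(benzyloxy)phenyl]-3-hydroxy-4H-chromen-4-one | O=c1c(O)c(-c2ccc(OCc3ccccc3)cc2)oc2c(OCc3ccccc3)c(OCc3ccccc3)ccc12 | intermediate
15 | 3,7,8-tris(benzyloxy)-2-[4-(benzyloxy)phenyl]-4H-chromen-4-one | O=c1c(OCc2ccccc2)c(-c2ccc(OCc3ccccc3)cc2)oc2c(OCc3ccccc3)c(OCc3ccccc3)ccc12 | intermediate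
16 | (2R,3S)-3,7,8-tris(benzyloxy)-2-[4-(benzyloxy)phenyl]chroman-4-one (2,3-cis) | c1cc2c(c(OCc3ccccc3)c1OCc1ccccc1)O[C@H](c1ccc(OCc3ccccc3)cc1)[C@H](OCc1ccccc1)C2=O | intermediate (not isolated)
17 | (2R,3R,4R)-3,7,8-tris(benzyloxy)-2-[4-(benzyloxy)phenyl]chroman-4-ol (2,3-cis-3,4-cis) | c1cc2c(c(OCc3ccccc3)c1OCc1ccccc1)O[C@H](c1ccc(OCc3ccccc3)cc1)[C@H](OCc1ccccc1)[C@@H]2O | intermediate
18 | (2R,3S,4S)-3,7,8-tris(benzyloxy)-2-[4-(benzyloxy)phenyl]-4-(benzylsulfanyl)chromane (2,3-cis-3,4-trans) | c1cc2c(c(OCc3ccccc3)c1OCc1ccccc1)O[C@H](c1ccc(OCc3ccccc3)cc1)[C@H](OCc1ccccc1)[C@H]2SCc1ccccc1 | intermediate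
19 | (2R,3R,4R)-3,7,8-tris(benzyloxy)-2-[4-(benzyloxy)phenyl]-4-[(2R,3S,4R)-3,7,8-tris(benzyloxy)-2-[3,4-bis(benzyloxy)phenyl]-4-(tert-butyldimethylsilyloxy)chroman-6-yl]chromane (upper unit 2,3-cis-3,4-trans, lower unit all-cis) | C(Oc1ccc([C@H]2Oc3c(ccc(OCc4ccccc4)c3OCc3ccccc3)[C@H](c3cc4c(c(OCc5ccccc5)c3OCc3ccccc3)O[C@H](c3ccc(OCc5ccccc5)c(OCc5ccccc5)c3)[C@H](OCc3ccccc3)[C@@H]4O[Si](C)(C)C(C)(C)C)[C@H]2OCc2ccccc2)cc1)c1ccccc1 | intermediate
20 | (2R,3R,4S)-4-[(2R,3S,4R)-4-(tert-butyldimethylsilyloxy)-2-(3,4-dihydroxyphenyl)-3,7,8-trihydroxychroman-6-yl]-2-(4-hydroxyphenyl)chromane-3,7,8-triol | Oc1ccc([C@H]2Oc3c(ccc(O)c3O)[C@H](c3cc4c(c(O)c3O)O[C@H](c3ccc(O)c(O)c3)[C@H](O)[C@@H]4O[Si](C)(C)C(C)(C)C)[C@H]2O)cc1 | intermediate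
21 | (2R,3R,4S)-4-[(2R,3R,4R)-2-(3,4-dihydroxyphenyl)-3,4,7,8-tetrahydroxychroman-6-yl]-2-(4-hydroxyphenyl)chromane-3,7,8-triol, epioritin-(4β→6)-melacacidin | Oc1ccc([C@H]2Oc3c(ccc(O)c3O)[C@H](c3cc4c(c(O)c3O)O[C@H](c3ccc(O)c(O)c3)[C@H](O)[C@@H]4O)[C@H]2O)cc1 | target

## Step count and risks

Total step count: 14. Longest linear sequence: 9 steps (1, 2, 3, 4, 5, 6, 12, 13, 14, from compound 1).

Three steps most likely to fail:

Step 5 (new hydrogenation, lower unit). The tetrasubstituted, electron-rich C2=C3 bond may react slowly or with low enantioselectivity, or 8 may epimerise at C3 before its ketone is reduced. The fallback sets out from 7 and gives up asymmetric induction. 7 is hydrogenated over PtO2 (H2 5 bar, EtOAc, 25 °C), the classical heterogeneous all-cis reduction of flavonol derivatives in which all three hydrogens come from the catalyst face, to give racemic all-cis 3,7,8-tris(benzyloxy)-2-[3,4-bis(benzyloxy)phenyl]chroman-4-ol F1. Preparative supercritical-fluid chromatography on an amylose tris(3,5-dimethylphenylcarbamate) phase (CO2/iPrOH) then separates the (2R,3R,4R) enantiomer, which is 9, and the route is rejoined there.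

Step 10 (new hydrogenation, upper unit). The risks are the same as in step 5. The fallback sets out from 15: heterogeneous hydrogenation (H2 5 bar, PtO2, EtOAc, 25 °C) gives racemic all-cis 3,7,8-tris(benzyloxy)-2-[4-(benzyloxy)phenyl]chroman-4-ol F2. Chromatography on the same chiral phase gives the (2R,3R,4R) enantiomer, which is 17, and the route is rejoined there.

Step 12 (interflavan coupling). The fully benzylated ring A of 10 is only a moderate nucleophile, so the cation from 18 may oligomerise or eliminate instead. The fallback sets out from 10 and 18 and uses a free-phenol nucleophile. 10 is first debenzylated (H2, Pd(OH)2/C, THF/EtOAc; the benzylic silyl ether stays) to (2R,3S,4R)-4-(tert-butyldimethylsilyloxy)-2-(3,4-dihydroxyphenyl)chromane-3,7,8-triol F3, whose free 7-OH makes C6 far more nucleophilic (phenol ortho-alkylation, as in biomimetic proanthocyanidin couplings). F3 (3 equiv) is alkylated by 18 with AgBF4 and 2,6-di-tert-butyl-4-methylpyridine in THF at 0 °C to give (2R,3R,4S)-3,7,8-tris(benzyloxy)-2-[4-(benzyloxy)phenyl]-4-[(2R,3S,4R)-4-(tert-butyldimethylsilyloxy)-2-(3,4-dihydroxyphenyl)-3,7,8-trihydroxychroman-6-yl]chromane F4. Hydrogenolysis of F4 (H2, Pd(OH)2/C, THF/EtOAc) gives 20, where the route is rejoined before step 14.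

## Further compounds

F1 | step 5 | racemic all-cis 3,7,8-tris(benzyloxy)-2-[3,4-bis(benzyloxy)phenyl]chroman-4-ol (both enantiomers written) | c1cc2c(c(OCc3ccccc3)c1OCc1ccccc1)O[C@H](c1ccc(OCc3ccccc3)c(OCc3ccccc3)c1)[C@H](OCc1ccccc1)[C@@H]2O.c1cc2c(c(OCc3ccccc3)c1OCc1ccccc1)O[C@@H](c1ccc(OCc3ccccc3)c(OCc3ccccc3)c1)[C@@H](OCc1ccccc1)[C@H]2O
F2 | step 10 | racemic all-cis 3,7,8-tris(benzyloxy)-2-[4-(benzyloxy)phenyl]chroman-4-ol (both enantiomers written) | c1cc2c(c(OCc3ccccc3)c1OCc1ccccc1)O[C@H](c1ccc(OCc3ccccc3)cc1)[C@H](OCc1ccccc1)[C@@H]2O.c1cc2c(c(OCc3ccccc3)c1OCc1ccccc1)O[C@@H](c1ccc(OCc3ccccc3)cc1)[C@@H](OCc1ccccc1)[C@H]2O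
F3 | step 12 | (2R,3S,4R)-4-(tert-butyldimethylsilyloxy)-2-(3,4-dihydroxyphenyl)chromane-3,7,8-triol | c1cc2c(c(O)c1O)O[C@H](c1ccc(O)c(O)c1)[C@H](O)[C@@H]2O[Si](C)(C)C(C)(C)C
F4 | step 12 | (2R,3R,4S)-3,7,8-tris(benzyloxy)-2-[4-(benzyloxy)phenyl]-4-[(2R,3S,4R)-4-(tert-butyldimethylsilyloxy)-2-(3,4-dihydroxyphenyl)-3,7,8-trihydroxychroman-6-yl]chromane | C(Oc1ccc([C@H]2Oc3c(ccc(OCc4ccccc4)c3OCc3ccccc3)[C@H](c3cc4c(c(O)c3O)O[C@H](c3ccc(O)c(O)c3)[C@H](O)[C@@H]4O[Si](C)(C)C(C)(C)C)[C@H]2OCc2ccccc2)cc1)c1ccccc1
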